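Ring A of the target flavone is an acylphloroglucinol: oxygens at C5, C7 and C8a alternate with carbons, and C4a carries the acyl carbon C4. This pattern is that of a folded triketide, so the route disconnects the C4a–C5 bond. In one operation, a Claisen-type cyclisation of an open-chain cinnamoyl 3,5,7-triketo ester closes ring A as a 2',4',6'-trihydroxychalcone, which is then closed to ring C and dehydrogenated. The precursor is a methyl (E)-9-aryl-3,5,7-trioxonon-8-enoate whose aryl group is the finished, enantiopure ring B: a (2S,3S)-dihydrobenzofuran bearing the prenyl group, a free tertiary alcohol and a silylated benzylic alcohol.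

Key step: step 12

Remarks on the chemistry
- In the target the C3 hydroxyl and the C2 2-hydroxypropan-2-yl group of the dihydrobenzofuran are trans, (2S,3S). Ring B is therefore made by phenoxide opening, with inversion, of a threo epoxy alcohol.
- The tertiary alcohol is carried free from step 8 on. As an alkoxide it is inert, and it costs one equivalent of the polyanion in step 11.
- Flavanone 20 is carried as both C2 epimers, since that centre is removed in step 14.
- Acid is avoided after step 8, because 3-hydroxy-2-(2-hydroxypropan-2-yl)-2,3-dihydrobenzofurans are prone to acid-induced loss of water (and acetone) to benzofurans.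
- A quinone dehydrogenation of the flavanone is not used, because a hydride-abstracting quinone could attack the prenyl methylene and aromatise the dihydrobenzofuran. The C2–C3 double bond is introduced through the silyl enol ether instead.
- Reagent 9 (commercial THF solution) and amide 16 are taken as purchased.

Step 1
Reactants: 1 dehydroacetic acid
Product: 2 methyl 3,5-dioxohexanoate
Conditions: Mg(OMe)2, MeOH, reflux; cold dilute aq. HCl
Reagents that add atoms: methanol (solvent, delivered as Mg(OMe)2), CO
Why: Methoxide opens the pyranone lactone and removes the 3-acetyl group by retro-Claisen cleavage, a known methanolysis of dehydroacetic acid; the diketo ester is held as its magnesium chelate until acidification.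

Step 2
Reactants: 3 4-bromophenol; 4 1-bromo-3-methylbut-2-ene
Product: 5 4-bromo-2-(3-methylbut-2-en-1-yl)phenol
Conditions: NaH, toluene, 0 °C; then 4, rt to 40 °C
Reagents that add atoms: none
Why: Ortho C-alkylation of a sodium phenoxide: as a tight ion pair in a non-polar solvent the phenoxide reacts at the ortho carbon, the para position being blocked by bromine; O-alkylated and dialkylated material is removed by chromatography.

Step 3
Reactants: 5 4-bromo-2-(3-methylbut-2-en-1-yl)phenol
Product: 7 5-bromo-2-hydroxy-3-(3-methylbut-2-en-1-yl)benzaldehyde, via salicyl alcohol 6 (not isolated)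
Conditions: MgCl2, Et3N, (CH2O)n, MeCN, reflux
Reagents that add atoms: paraformaldehyde (reacts as formaldehyde), C=O
Why: Casnati–Skattebøl ortho-formylation: the magnesium phenoxide directs hydroxymethylation to the only free ortho position, and a second formaldehyde oxidises the benzylic alkoxide by hydride transfer.

Step 4
Reactants: 7 5-bromo-2-hydroxy-3-(3-methylbut-2-en-1-yl)benzaldehyde
Product: 8 5-bromo-3-(3-methylbut-2-en-1-yl)-2-[(triisopropylsilyl)oxy]benzaldehyde
Conditions: TIPSOTf, 2,6-lutidine, CH2Cl2, 0 °C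
Reagents that add atoms: triisopropylsilyl trifluoromethanesulfonate, CC(C)[Si](OS(=O)(=O)C(F)(F)F)(C(C)C)C(C)C
Why: Phenol silylation with a silyl triflate, which reaches even a flanked, hydrogen-bonded phenol; the bulky TIPS ether tolerates the next three steps, resists transfer to a neighbouring alkoxide, and is later removed by fluoride to trigger ring closure.

Step 5
Reactants: 8 5-bromo-3-(3-methylbut-2-en-1-yl)-2-[(triisopropylsilyl)oxy]benzaldehyde; 9 (2-methylprop-1-en-1-yl)magnesium bromide
Product: 10 racemic 1-{5-bromo-3-(3-methylbut-2-en-1-yl)-2-[(triisopropylsilyl)oxy]phenyl}-3-methylbut-2-en-1-ol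
Conditions: THF, −78 to −20 °C; aq. NH4Cl
Reagents that add atoms: none
Why: Grignard 1,2-addition to the aldehyde; the aryl bromide does not exchange at this temperature, and the racemic carbinol is resolved in the next step.

Step 6
Reactants: 10 racemic allylic alcohol
Product: 11 (1R)-1-{5-bromo-3-(3-methylbut-2-en-1-yl)-2-[(triisopropylsilyl)oxy]phenyl}-3-methylbut-2-en-1-ol
Conditions: Ti(OiPr)4 (cat.), D-(−)-diisopropyl tartrate, t-BuOOH (0.6 equiv), 4 Å molecular sieves, CH2Cl2, −20 °C, run past half conversion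
Reagents that add atoms: none
Why: Sharpless kinetic resolution: with the D-(−)-tartrate the (S)-enantiomer is epoxidised faster (to its erythro epoxy alcohol), so the (R)-alcohol, which becomes C3 of ring B, is recovered with an enantiomeric purity that rises with conversion; the prenyl alkene has no directing hydroxyl and should not react.

Step 7
Reactants: 11 (R)-allylic alcohol
Product: 12 (S)-{5-bromo-3-(3-methylbut-2-en-1-yl)-2-[(triisopropylsilyl)oxy]phenyl}[(2R)-3,3-dimethyloxiran-2-yl]methanol (threo)
Conditions: VO(acac)2 (cat.), t-BuOOH, CH2Cl2, 0 °C to rt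
Reagents that add atoms: tert-butyl hydroperoxide, CC(C)(C)OO
Why: Hydroxyl-directed vanadium-catalysed epoxidation, which touches only the allylic alcohol alkene; the cis methyl group forces the carbinol hydrogen into the alkene plane (A(1,3) strain), so oxygen is delivered from the hydroxyl-bearing face and the threo isomer with the (2R) epoxide centre should predominate, the minor erythro isomer being separated (the carbinol descriptor changes from R to S only because the ranking of its neighbours changes).

Step 8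
Reactants: 12 threo epoxy alcohol
Product: 14 (2S,3S)-5-bromo-2-(2-hydroxypropan-2-yl)-7-(3-methylbut-2-en-1-yl)-2,3-dihydro-1-benzofuran-3-ol, via phenol epoxy alcohol 13 (not isolated)
Conditions: Bu4NF, THF, 0 to 50 °C; aq. NH4Cl
Reagents that add atoms: none
Why: Fluoride cleaves the aryl silyl ether and the phenoxide opens the epoxide in a 5-exo-tet SN2 reaction at the less substituted carbon; inversion there converts the (2R) epoxide centre into C2 (S) of the ring and places the two substituents trans, a base-mediated closure known for o-hydroxyphenyl epoxy carbinols.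

Step 9
Reactants: 14 trans-diol
Product: 15 2-[(2S,3S)-5-bromo-3-{[tert-butyl(dimethyl)silyl]oxy}-7-(3-methylbut-2-en-1-yl)-2,3-dihydro-1-benzofuran-2-yl]propan-2-ol
Conditions: TBSCl, imidazole, DMF, rt
Reagents that add atoms: tert-butyldimethylsilyl chloride, CC(C)(C)[Si](C)(C)Cl
Why: Sterically selective silylation: the secondary benzylic hydroxyl reacts and the tertiary one does not; the ether blocks ionisation and oxidation at the benzylic carbon in the later steps.

Step 10
Reactants: 15 aryl bromide; 16 N-methoxy-N-methylprop-2-enamide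
Product: 17 (2E)-3-[(2S,3S)-3-{[tert-butyl(dimethyl)silyl]oxy}-2-(2-hydroxypropan-2-yl)-7-(3-methylbut-2-en-1-yl)-2,3-dihydro-1-benzofuran-5-yl]-N-methoxy-N-methylprop-2-enamide
Conditions: Pd(OAc)2 (cat.), P(o-tol)3, Et3N, DMF, 100 °C
Reagents that add atoms: none
Why: Mizoroki–Heck coupling; syn insertion and β-hydride elimination give the E-cinnamamide, and the trisubstituted prenyl alkene is too hindered to insert.

Step 11
Reactants: 17 Weinreb cinnamamide; 2 methyl 3,5-dioxohexanoate
Product: 18 methyl (8E)-9-[(2S,3S)-3-{[tert-butyl(dimethyl)silyl]oxy}-2-(2-hydroxypropan-2-yl)-7-(3-methylbut-2-en-1-yl)-2,3-dihydro-1-benzofuran-5-yl]-3,5,7-trioxonon-8-enoate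
Conditions: 2 (2.5 equiv), LiN(iPr)2 (7.6 equiv), THF, −78 to 0 °C; then 17, −78 to 0 °C; AcOH, −78 °C, pH 5 buffer
Reagents that add atoms: none
Why: Terminal acylation of a 1,3,5-tricarbonyl polyanion: the trianion of 2 reacts at its most basic carbon C6 and adds 1,2 to the Weinreb amide, whose chelated tetrahedral adduct survives until the quench and so prevents a second addition; the excess covers the equivalent consumed by the tertiary hydroxyl, and 18 is used promptly as its enol mixture.

Step 12
Reactants: 18 cinnamoyl triketo ester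
Product: 19 (2E)-3-[(2S,3S)-3-{[tert-butyl(dimethyl)silyl]oxy}-2-(2-hydroxypropan-2-yl)-7-(3-methylbut-2-en-1-yl)-2,3-dihydro-1-benzofuran-5-yl]-1-(2,4,6-trihydroxyphenyl)prop-2-en-1-one
Conditions: Mg(OMe)2 (5 equiv), MeOH, N2, reflux; cold dilute aq. HCl to pH 4
Reagents that add atoms: none
Why: Excess Mg(OMe)2 converts 18 into its magnesium polyenolate, in which the carbanion at C6 (flanked by the C5 and C7 carbonyls) adds to the ester carbonyl C1; loss of methoxide gives the 2-acylcyclohexane-1,3,5-trione, which enolises to the aromatic triol. The closest known reaction is the base-induced Claisen (Dieckmann-type) cyclisation of 3,5,7-triketo esters to acylphloroglucinols, including cinnamoyl chains that give 2',4',6'-trihydroxychalcones. Ring A closes in the 6-exo-trig mode (enolate carbon onto an exocyclic C=O), forming the C4a–C5 bond of the later flavone. No stereocentre is formed, and the two ring B centres carry no acidic hydrogen and are not affected. The step needs the Claisen mode to win over aldol closure (C2 onto C7, which would give a styryl resorcylate) and over enol lactonisation to a pyranone: the ester rather than the acid keeps C1 electrophilic, full enolisation of all three ketones under excess alkoxide removes the ketone electrophile that the aldol needs, and magnesium chelation in dry methanol folds C1 onto C6. Methoxide matches the methyl ester, so transesterification changes nothing, and its conjugate addition to the enone is reversible.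

Step 13
Reactants: 19 chalcone
Product: 20 5,7-dihydroxy-2-[(2S,3S)-3-{[tert-butyl(dimethyl)silyl]oxy}-2-(2-hydroxypropan-2-yl)-7-(3-methylbut-2-en-1-yl)-2,3-dihydro-1-benzofuran-5-yl]-2,3-dihydro-4H-chromen-4-one (both C2 epimers)
Conditions: NaOAc, EtOH, reflux
Reagents that add atoms: none
Why: Base-catalysed intramolecular oxa-Michael addition (chalcone–flavanone isomerisation, 6-endo-trig) of a 2'-phenoxide; the new C2 centre forms without control and both epimers are used, since it is removed in step 14.

Step 14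
Reactants: 20 flavanone
Product: 23 5,7-dihydroxy-2-[(2S,3S)-3-{[tert-butyl(dimethyl)silyl]oxy}-2-(2-hydroxypropan-2-yl)-7-(3-methylbut-2-en-1-yl)-2,3-dihydro-1-benzofuran-5-yl]-4H-chromen-4-one, via silyl enol ether 21 (not isolated), via silylated flavone 22 (not isolated)
Conditions: TMSOTf, Et3N, CH2Cl2, 0 °C; filter, concentrate; Pd(OAc)2, MeCN, rt; K2CO3, MeOH, rt
Reagents that add atoms: none
Why: Soft enolisation gives the trimethylsilyl enol ether and masks the phenols and the tertiary alcohol; Saegusa–Ito oxidation (palladation at C3, then β-hydride elimination of the C2 hydrogen) installs the C2–C3 double bond at room temperature without touching the prenyl group or ring B; methanolysis then removes the trimethylsilyl groups and leaves the TBS ether.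

Step 15
Reactants: 23 silylated flavone
Product: 24 5,7-dihydroxy-2-[(2S,3S)-3-hydroxy-2-(2-hydroxypropan-2-yl)-7-(3-methylbut-2-en-1-yl)-2,3-dihydro-1-benzofuran-5-yl]-4H-chromen-4-one (target)
Conditions: Bu4NF, AcOH, THF, rt
Reagents that add atoms: none
Why: Fluoride-mediated cleavage of the secondary silyl ether under buffered, non-acidic conditions; neither stereocentre is touched, and the benzylic alcohol is not exposed to acid.

Compound list
1 | dehydroacetic acid (3-acetyl-4-hydroxy-6-methyl-2H-pyran-2-one) | CC(=O)C1=C(O)C=C(C)OC1=O | starting material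
2 | methyl 3,5-dioxohexanoate | COC(=O)CC(=O)CC(C)=O | intermediate
3 | 4-bromophenol | Oc1ccc(Br)cc1 | starting material
4 | 1-bromo-3-methylbut-2-ene | CC(C)=CCBr | starting material
5 | 4-bromo-2-(3-methylbut-2-en-1-yl)phenol | CC(C)=CCc1cc(Br)ccc1O | intermediate
6 | 4-bromo-2-(hydroxymethyl)-6-(3-methylbut-2-en-1-yl)phenol (salicyl alcohol, not isolated) | CC(C)=CCc1cc(Br)cc(CO)c1O | intermediate
7 | 5-bromo-2-hydroxy-3-(3-methylbut-2-en-1-yl)benzaldehyde | CC(C)=CCc1cc(Br)cc(C=O)c1O | intermediate
8 | 5-bromo-3-(3-methylbut-2-en-1-yl)-2-[(triisopropylsilyl)oxy]benzaldehyde | CC(C)=CCc1cc(Br)cc(C=O)c1O[Si](C(C)C)(C(C)C)C(C)C | intermediate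
9 | (2-methylprop-1-en-1-yl)magnesium bromide | CC(C)=C[Mg]Br | starting material
10 | racemic 1-{5-bromo-3-(3-methylbut-2-en-1-yl)-2-[(triisopropylsilyl)oxy]phenyl}-3-methylbut-2-en-1-ol | CC(C)=CCc1cc(Br)cc(C(O)C=C(C)C)c1O[Si](C(C)C)(C(C)C)C(C)C | intermediate
11 | (1R)-1-{5-bromo-3-(3-methylbut-2-en-1-yl)-2-[(triisopropylsilyl)oxy]phenyl}-3-methylbut-2-en-1-ol | CC(C)=CCc1cc(Br)cc([C@H](O)C=C(C)C)c1O[Si](C(C)C)(C(C)C)C(C)C | intermediate
12 | (S)-{5-bromo-3-(3-methylbut-2-en-1-yl)-2-[(triisopropylsilyl)oxy]phenyl}[(2R)-3,3-dimethyloxiran-2-yl]methanol (threo) | CC(C)=CCc1cc(Br)cc([C@H](O)[C@H]2OC2(C)C)c1O[Si](C(C)C)(C(C)C)C(C)C | intermediate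
13 | 4-bromo-2-{(S)-[(2R)-3,3-dimethyloxiran-2-yl](hydroxy)methyl}-6-(3-methylbut-2-en-1-yl)phenol (not isolated) | CC(C)=CCc1cc(Br)cc([C@H](O)[C@H]2OC2(C)C)c1O | intermediate
14 | (2S,3S)-5-bromo-2-(2-hydroxypropan-2-yl)-7-(3-methylbut-2-en-1-yl)-2,3-dihydro-1-benzofuran-3-ol (trans) | CC(C)=CCc1cc(Br)cc2c1O[C@H](C(C)(C)O)[C@H]2O | intermediate
15 | 2-[(2S,3S)-5-bromo-3-{[tert-butyl(dimethyl)silyl]oxy}-7-(3-methylbut-2-en-1-yl)-2,3-dihydro-1-benzofuran-2-yl]propan-2-ol | CC(C)=CCc1cc(Br)cc2c1O[C@H](C(C)(C)O)[C@H]2O[Si](C)(C)C(C)(C)C | intermediate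
16 | N-methoxy-N-methylprop-2-enamide | C=CC(=O)N(C)OC | starting material
17 | (2E)-3-[(2S,3S)-3-{[tert-butyl(dimethyl)silyl]oxy}-2-(2-hydroxypropan-2-yl)-7-(3-methylbut-2-en-1-yl)-2,3-dihydro-1-benzofuran-5-yl]-N-methoxy-N-methylprop-2-enamide | CC(C)=CCc1cc(/C=C/C(=O)N(C)OC)cc2c1O[C@H](C(C)(C)O)[C@H]2O[Si](C)(C)C(C)(C)C | intermediate
18 | methyl (8E)-9-[(2S,3S)-3-{[tert-butyl(dimethyl)silyl]oxy}-2-(2-hydroxypropan-2-yl)-7-(3-methylbut-2-en-1-yl)-2,3-dihydro-1-benzofuran-5-yl]-3,5,7-trioxonon-8-enoate | CC(C)=CCc1cc(/C=C/C(=O)CC(=O)CC(=O)CC(=O)OC)cc2c1O[C@H](C(C)(C)O)[C@H]2O[Si](C)(C)C(C)(C)C | intermediate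
19 | (2E)-3-[(2S,3S)-3-{[tert-butyl(dimethyl)silyl]oxy}-2-(2-hydroxypropan-2-yl)-7-(3-methylbut-2-en-1-yl)-2,3-dihydro-1-benzofuran-5-yl]-1-(2,4,6-trihydroxyphenyl)prop-2-en-1-one | CC(C)=CCc1cc(/C=C/C(=O)c3c(O)cc(O)cc3O)cc2c1O[C@H](C(C)(C)O)[C@H]2O[Si](C)(C)C(C)(C)C | intermediate
20 | 5,7-dihydroxy-2-[(2S,3S)-3-{[tert-butyl(dimethyl)silyl]oxy}-2-(2-hydroxypropan-2-yl)-7-(3-methylbut-2-en-1-yl)-2,3-dihydro-1-benzofuran-5-yl]-2,3-dihydro-4H-chromen-4-one (both C2 epimers) | CC(C)=CCc1cc(C3CC(=O)c4c(O)cc(O)cc4O3)cc2c1O[C@H](C(C)(C)O)[C@H]2O[Si](C)(C)C(C)(C)C | intermediate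
21 | 4,5,7-tris(trimethylsilyloxy)-2H-chromene derived from 20, tertiary hydroxyl also trimethylsilylated (silyl enol ether, both C2 epimers, not isolated) | CC(C)=CCc1cc(C3C=C(O[Si](C)(C)C)c4c(O[Si](C)(C)C)cc(O[Si](C)(C)C)cc4O3)cc2c1O[C@H](C(C)(C)O[Si](C)(C)C)[C@H]2O[Si](C)(C)C(C)(C)C | intermediate
22 | 5,7-bis(trimethylsilyloxy)flavone corresponding to 23, tertiary hydroxyl trimethylsilylated (not isolated) | CC(C)=CCc1cc(-c3cc(=O)c4c(O[Si](C)(C)C)cc(O[Si](C)(C)C)cc4o3)cc2c1O[C@H](C(C)(C)O[Si](C)(C)C)[C@H]2O[Si](C)(C)C(C)(C)C | intermediate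
23 | 5,7-dihydroxy-2-[(2S,3S)-3-{[tert-butyl(dimethyl)silyl]oxy}-2-(2-hydroxypropan-2-yl)-7-(3-methylbut-2-en-1-yl)-2,3-dihydro-1-benzofuran-5-yl]-4H-chromen-4-one | CC(C)=CCc1cc(-c3cc(=O)c4c(O)cc(O)cc4o3)cc2c1O[C@H](C(C)(C)O)[C@H]2O[Si](C)(C)C(C)(C)C | intermediate
24 | 5,7-dihydroxy-2-[(2S,3S)-3-hydroxy-2-(2-hydroxypropan-2-yl)-7-(3-methylbut-2-en-1-yl)-2,3-dihydro-1-benzofuran-5-yl]-4H-chromen-4-one (CNP0172554.1) | CC(C)=CCc1cc(-c2cc(=O)c3c(O)cc(O)cc3o2)cc2c1O[C@H](C(C)(C)O)[C@H]2O | target

Total step count: 15. Longest linear sequence: 14 steps (3 to 24, steps 2–15); step 1 is a one-step side branch that joins at step 11.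

Steps most likely to fail

1. Step 12 (key step). The polyenolate may close in the aldol sense (C2 onto C7) or lactonise through an enol oxygen instead of undergoing the Claisen closure, and methoxide may fragment the chain by retro-Claisen cleavage. The fallback gives up the polyketide closure and builds the chalcone from a preformed ring A; it sets out from 15 and comes back at 19. Bromine–lithium exchange on 15 (n-BuLi, 2.2 equiv, THF, −78 °C; the first equivalent forms the alkoxide) followed by DMF should give the aryl aldehyde F1. Claisen–Schmidt condensation of F1 with the diallyl acetophenone F2 (from commercial 2',4',6'-trihydroxyacetophenone, allyl bromide and K2CO3 in acetone) under KOH in EtOH should give the diallyl chalcone F3. Pd(PPh3)4 with morpholine in THF should then remove both allyl groups and give 19.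

2. Step 11. Proton exchange between the trilithio species and the product, conjugate addition to the unsaturated amide, or cyclisation of the free triketo ester during the acidic work-up may erode the acylation. The fallback masks the ester terminus as a dioxinone and uses a dianion; it sets out from 17 and comes back at 18. The lithium dienolate of commercial 2,2,6-trimethyl-4H-1,3-dioxin-4-one (LiN(iPr)2, THF, −78 °C) is acetylated with N-acetylimidazole to the keto-dioxinone F4. Its dianion (LiN(iPr)2, 2 equiv, THF, −78 °C) is acylated at the terminal methyl by 17 to give the diketo-dioxinone F5. Brief heating of F5 with methanol in toluene at about 100 °C releases an acylketene, which methanol traps as 18 under neutral conditions; 18 would go directly into step 12.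

3. Step 7. Facial selectivity in the directed epoxidation may be weak, and the hindered benzylic carbinol may be oxidised to the enone instead. The fallback sets the epoxide centre by reagent control and corrects the carbinol centre afterwards; it sets out from 10 and comes back at 12. Racemate 10 is epoxidised under the conditions of step 6 to about half conversion, and the erythro epoxy alcohol F6 formed from the (S)-enantiomer is isolated. A Mitsunobu reaction (4-nitrobenzoic acid, PPh3, DIAD, toluene, 0 °C) inverts the carbinol centre to the threo 4-nitrobenzoate F7, and K2CO3 in MeOH releases 12.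

Further compounds
F1 | step 12 | (2S,3S)-3-{[tert-butyl(dimethyl)silyl]oxy}-2-(2-hydroxypropan-2-yl)-7-(3-methylbut-2-en-1-yl)-2,3-dihydro-1-benzofuran-5-carbaldehyde | CC(C)=CCc1cc(C=O)cc2c1O[C@H](C(C)(C)O)[C@H]2O[Si](C)(C)C(C)(C)C
F2 | step 12 | 1-[2-hydroxy-4,6-bis(prop-2-en-1-yloxy)phenyl]ethan-1-one | CC(=O)c1c(O)cc(OCC=C)cc1OCC=C
F3 | step 12 | (2E)-3-[(2S,3S)-3-{[tert-butyl(dimethyl)silyl]oxy}-2-(2-hydroxypropan-2-yl)-7-(3-methylbut-2-en-1-yl)-2,3-dihydro-1-benzofuran-5-yl]-1-[2-hydroxy-4,6-bis(prop-2-en-1-yloxy)phenyl]prop-2-en-1-one | CC(C)=CCc1cc(/C=C/C(=O)c3c(O)cc(OCC=C)cc3OCC=C)cc2c1O[C@H](C(C)(C)O)[C@H]2O[Si](C)(C)C(C)(C)C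
F4 | step 11 | 2,2-dimethyl-6-(2-oxopropyl)-4H-1,3-dioxin-4-one | CC(=O)CC1=CC(=O)OC(C)(C)O1
F5 | step 11 | 6-{(5E)-6-[(2S,3S)-3-{[tert-butyl(dimethyl)silyl]oxy}-2-(2-hydroxypropan-2-yl)-7-(3-methylbut-2-en-1-yl)-2,3-dihydro-1-benzofuran-5-yl]-2,4-dioxohex-5-en-1-yl}-2,2-dimethyl-4H-1,3-dioxin-4-one | CC(C)=CCc1cc(/C=C/C(=O)CC(=O)CC3=CC(=O)OC(C)(C)O3)cc2c1O[C@H](C(C)(C)O)[C@H]2O[Si](C)(C)C(C)(C)C
F6 | step 7 | (R)-{5-bromo-3-(3-methylbut-2-en-1-yl)-2-[(triisopropylsilyl)oxy]phenyl}[(2R)-3,3-dimethyloxiran-2-yl]methanol (erythro) | CC(C)=CCc1cc(Br)cc([C@@H](O)[C@H]2OC2(C)C)c1O[Si](C(C)C)(C(C)C)C(C)C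
F7 | step 7 | (S)-{5-bromo-3-(3-methylbut-2-en-1-yl)-2-[(triisopropylsilyl)oxy]phenyl}[(2R)-3,3-dimethyloxiran-2-yl]methyl 4-nitrobenzoate (threo) | CC(C)=CCc1cc(Br)cc([C@H](OC(=O)c3ccc(cc3)[N+](=O)[O-])[C@H]2OC2(C)C)c1O[Si](C(C)C)(C(C)C)C(C)C
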